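Lignan numbering is used throughout: the tetrahydrofuran is O–C7–C8–C8'–C9', ring A sits on C7, C9 is the oxymethyl carbon on C8, and C7' is the benzylic carbon on C8' that carries ring B. Ar = 4-[(tert-butyldimethylsilyl)oxy]-3-methoxyphenyl.

## The problem

Agastinol 18 is a 7,9'-epoxylignan: a tetrahydrofuran with the guaiacyl ring A on C7, a (4-hydroxybenzoyl)oxymethyl group (C9) on C8 and the ring B benzyl group (C7') on C8'. The three contiguous ring stereocentres are 7R,8S,8'S, with ring A trans to the C9 arm and the C9 arm cis to the benzyl group, so the C8/C8' relationship is the less stable one and cannot be reached by equilibration. Only C7 carries a heteroatom and can be set by asymmetric carbonyl addition; it can then direct C8 by 1,2-induction in a five-membered ring, and C8 can direct a face-selective reduction at a trigonal C8'. The C7–O bond is a benzylic ether para to an oxygenated arene: acid ionises it (epimerisation, or Friedel–Crafts closure by ring B to an aryltetralin) and Pd/C hydrogenolysis cleaves it. The molecule ends with three free phenols and one ester, which must be placed on the single aliphatic hydroxyl (C9) without acylating a phenol. The feature that opens the synthesis is that O–C7–C8–C8'–C9' is a γ-lactone in disguise. With C9' as a carbonyl carbon, C8 and C8' are the β- and α-carbons of a γ-aryl butenolide, C9 is a one-carbon nucleophile for the β-carbon, and C7' with ring B is an aldehyde for the α-carbon. Both arenes then come from vanillin 1.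

## Retrosynthesis

**Ester, 18 ⇒ 16 + 17.** The ester is cut at the C9–O bond, giving (−)-lariciresinol 16 and 4-hydroxybenzoic acid 17. Cutting the acyl–O bond instead would call for an acylating agent, which would also esterify the phenols and force three protecting groups. A Mitsunobu reaction activates the alcohol, of which there is only one, so all phenols can stay free. The forward step must make carboxylate, not phenoxide, the nucleophile.

**C9–OH and phenols, 16 ⇒ 15.** The C9 hydroxyl is traced back to a C9–Si bond and both phenols to aryl silyl ethers, so that one Tamao oxidation in a fluoride medium unveils all three. A silylmethyl arm is preferred to a protected hydroxymethyl arm because it needs no protecting group and, while the lactone is still present, cannot translactonise onto C9'. Precursor 15 has no free hydroxyl at all.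

**C9' methylene, 15 ⇒ 14 ⇒ 13.** The ring CH2 is a reduced lactone carbonyl: lactol 14, then cis-lactone 13. Opening the lactone to a diol and re-closing would cost steps and expose the C7 carbinol. The forward reduction must not epimerise C8' (α to the carbonyl in 13) and must ionise C9' but not C7.

**C8' stereocentre, 13 ⇒ 12 ⇒ 10.** C8' is made trigonal: 13 comes from the (E)-benzylidene lactone 12, and 12 from aldol 10 by dehydration. Direct benzylation of a lactone enolate would form the same C8'–C7' bond but would put the benzyl group anti to the C8 arm, the wrong relationship. In the aldol/dehydration/hydrogenation sequence it is hydrogen that arrives anti to C9, which turns the same preference into the right one. The aldol centres then need no control.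

**Key disconnection, 10 ⇒ 6 + 8 + 2.** Both C8–C9 and C8'–C7' are cut, leaving butenolide 6, the (isopropoxydimethylsilyl)methyl Grignard reagent 8 and O-silylated vanillin 2. This uses the natural polarity of the lactone (β-carbon electrophilic, α-carbon nucleophilic after the addition). The neighbouring cut, C8–C8' between two C6–C3 halves, would require both centres to be set at once. The forward reaction must add 8 anti to ring A and must be faster than removal of the acidic benzylic C7–H of 6.

**Butenolide, 6 ⇒ 4 ⇒ 2 + 3.** Butenolide 6 is the lactone of the cis-γ-hydroxy enoate 5, available by semihydrogenation of ynoate 4. Cutting the carbinol–alkyne bond of 4 gives aldehyde 2 and methyl propiolate 3, joined by a catalytic asymmetric alkynylation that sets C7. Aldehyde 2 comes from vanillin 1 by silylation and serves twice. Reagent 8 comes from the commercial chloromethylsilane 7.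

## Roads not taken

Alternative 1: three-component palladium oxa-Michael/carbocyclisation/arylation.
- Cut: O–C7, C8–C8' and the C7'–ring B bond in one operation. The pieces are propargyl alcohol A1, the vanillin-derived benzylidene malonate A2 and the ring B aryl iodide A3.
- Forward step: the alkoxide of A1 adds to A2; the malonate anion attacks the alkyne activated by the arylpalladium species (divalent palladium) formed from A3 and Pd2(dba)3 (zerovalent palladium) with a chiral bisphosphine; reductive elimination gives the benzylidene tetrahydrofuran diester A4.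
- Merits: the ring and both aryl-bearing carbons of A4 are assembled in one catalytic step from three simple pieces. In convergence and in the length of the ring-forming phase this road is better than the chosen one.
- Weak points: C7 of A4 is formed in a reversible oxa-Michael step, so the chiral palladium complex must select between rapidly equilibrating adducts. In A4, C8 is a quaternary gem-diester, so one ester must be excised, the other reduced, and C8 set trans to C7 afterwards. C8' still has to be set by hydrogenation of the exocyclic alkene of A4, the same facial question as in the chosen plan. The benzyl ethers must finally be removed by hydrogenolysis next to the C7–O bond.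
- Comparison: the chosen plan sets against the shorter ring construction an absolute configuration that comes from a well-understood carbonyl addition, a C8 centre fixed in the key step by substrate control, and a C9 carbon that arrives at the right oxidation level with no excess carbon to remove.

Alternative 2: gold carbene O–H insertion to a 3-oxotetrahydrofuran.
- Cut: O–C9', with C8' arriving as a ketone. The precursor is the (1R,2S) homopropargylic alcohol A5.
- Forward step: Ph3PAuNTf2 (monovalent gold) activates the terminal alkyne of A5, a pyridine N-oxide transfers oxygen to C8', and the α-oxo gold carbene at C9' inserts into the C7 O–H bond to give the trans 3-oxotetrahydrofuran A6.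
- Merits: the ring closes under neutral conditions without touching C7 or C8, and no Lewis acid meets the benzylic ether. In this respect it is gentler than the lactol reduction of the chosen plan.
- Weak points: A5 must be made diastereo- and enantioselectively, which moves the stereochemical problem into an acyclic propargylation. A6 is a β-silyloxy ketone whose α-carbon is C8, so the basic olefination needed to bring in ring B invites epimerisation and β-elimination of silanol. After olefination the same hydrogenation face selection is needed. Ring B enters late, in two further steps.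
- Comparison: the chosen plan forms C8–C9 and C8'–C7' in one step and never exposes a β-oxygenated ketone to base. It pays with the low-temperature Lewis-acid step at C9'.

Alternative 3: remote C7–H etherification of a C2-symmetric diol monoester.
- Cut: O–C7, as the last skeletal event. The precursor is the (S,S)-diol mono-(4-benzyloxybenzoate) A7.
- Forward step: the C9' alkoxy radical of A7, generated with PhI(OAc)2 (trivalent iodine), I2 and visible light, abstracts the benzylic C7 hydrogen through a six-membered transition state. The oxidised C7 centre is captured by the same oxygen to give tri-O-benzyl agastinol A8.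
- Merits: if it worked it would be the shortest road. The C2 symmetry of the parent diol makes the mono-acylation that leads to A7 unambiguous, the ester is in place early, and the late chemoselective esterification of the chosen plan is avoided.
- Weak points: the electron-rich guaiacyl rings of A7 are substrates for electrophilic iodination by the acetyl hypoiodite formed in the medium. The C9 hydrogens α to the ester oxygen are also in a 1,5-relationship to the alkoxy radical, and β-fragmentation of that radical competes. The oxidised C7 intermediate is the cation that ring B can trap to an aryltetralin. The C7 configuration of A8 rests on a single substrate-controlled capture. The three benzyl ethers of A8 must then be hydrogenolysed beside the new benzylic C7–O bond.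
- Comparison: the chosen plan is longer, but every stereocentre is set by a polar, well-precedented reaction and the oxidation-prone arenes never meet an electrophilic iodine oxidant.

Key step: step 5

Assumption: the (R,R)-ProPhenol ligand, 2,6-bis{[(R)-2-(hydroxydiphenylmethyl)pyrrolidin-1-yl]methyl}-4-methylphenol, is taken to deliver the alkynyl group to the face of aldehyde 2 that gives the (S)-carbinol 4, by analogy with its zinc alkynylations of other aldehydes; if the sense proves opposite, the (S,S)-ligand is used with no other change.

Step 1
Reactants: 1 vanillin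
Product: 2 4-[(tert-butyldimethylsilyl)oxy]-3-methoxybenzaldehyde
Conditions: TBSCl (1.2 equiv), imidazole (2 equiv), DMF, 0 °C to rt
Reagents that add atoms: tert-butyldimethylsilyl chloride, CC(C)(C)[Si](C)(C)Cl
Why: Silyl ether formation on a phenol with TBSCl/imidazole is routine and leaves the aldehyde untouched; the phenol must be masked because a free ArOH would quench Me2Zn in step 2 and the Grignard reagent in step 5.

Step 2
Reactants: 2 4-[(tert-butyldimethylsilyl)oxy]-3-methoxybenzaldehyde; 3 methyl propiolate
Product: 4 methyl (4S)-4-Ar-4-hydroxybut-2-ynoate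
Conditions: Me2Zn (3 equiv), (R,R)-ProPhenol ligand (20 mol %), Ph3PO (40 mol %), toluene, 4 °C; aq. NH4Cl
Reagents that add atoms: none
Why: Zinc–ProPhenol catalysed asymmetric alkynylation of an aryl aldehyde: Me2Zn metallates the propiolate and the dinuclear zinc–ligand complex delivers the alkynyl group to one face of the aldehyde, which sets the future C7; the sense of induction rests on the assumption above.

Step 3
Reactants: 4 methyl (4S)-4-Ar-4-hydroxybut-2-ynoate
Product: 6 (5R)-5-Ar-furan-2(5H)-one, via (Z)-hydroxy enoate 5 (not isolated)
Conditions: H2 (1 atm), Pd/CaCO3 poisoned with Pb(OAc)2 (Lindlar catalyst), quinoline, EtOAc, rt; filter; PPTS (0.2 equiv), CH2Cl2, rt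
Reagents that add atoms: none
Why: Lindlar cis-semihydrogenation gives the (Z)-γ-hydroxy enoate 5, whose hydroxyl and ester are held cis and lactonise under mild acid with loss of methanol; the stereocentre is not involved, and its descriptor changes from S to R only because an alkynyl carbon outranks the aryl group whereas an alkenyl carbon does not.

Step 4
Reactants: 7 (chloromethyl)(isopropoxy)dimethylsilane
Product: 8 {[dimethyl(propan-2-yloxy)silyl]methyl}magnesium chloride
Conditions: Mg turnings (1.2 equiv), BrCH2CH2Br (cat.), THF, reflux then rt; titrated and used as a THF solution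
Reagents that add atoms: magnesium, [Mg]
Why: Direct magnesium insertion into the C–Cl bond of an α-chloromethylsilane is the standard preparation of this hydroxymethyl anion equivalent; the hindered isopropoxy group on silicon survives its own Grignard reagent.

Step 5
Reactants: 6 (5R)-5-Ar-furan-2(5H)-one; 8 {[dimethyl(propan-2-yloxy)silyl]methyl}magnesium chloride; 2 4-[(tert-butyldimethylsilyl)oxy]-3-methoxybenzaldehyde
Product: 10 (3S,4R,5R)-5-Ar-3-[hydroxy(Ar)methyl]-4-{[dimethyl(propan-2-yloxy)silyl]methyl}dihydrofuran-2(3H)-one (all-trans aldol lactone; both carbinol epimers), via chloromagnesium lactone enolate 9 (not isolated)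
Conditions: 8 (1.3 equiv), CuI (20 mol %), THF, −78 °C; 6 added slowly, −78 to −40 °C; then 2 (2 equiv), −78 °C; sat. aq. NH4Cl at −78 °C
Reagents that add atoms: none
Why: Transmetallation of 8 to CuI gives a (silylmethyl)cuprate (monovalent copper) that forms a π-complex with the butenolide, adds at the β-carbon C8 and reductively eliminates from trivalent copper, forming C8–C9 and the chloromagnesium enolate 9. The closest known reaction type is the copper-catalysed conjugate addition of Grignard reagents to 5-substituted furan-2(5H)-ones with aldehyde trapping of the enolate (tandem Michael–aldol), with the (isopropoxydimethylsilyl)methyl Grignard reagent as hydroxymethyl anion equivalent. No ring is closed; the lactone is carried through intact and becomes the tetrahydrofuran later. C8 is set by C7, because the planar butenolide is attacked on the face opposite the C7 aryl group, which gives the 7,8-trans relationship. C8' is set by C8, because enolate 9 adds to aldehyde 2 (forming C8'–C7') through a closed magnesium-bridged transition state on the face opposite the new silylmethyl arm; this centre and the uncontrolled carbinol centre are both erased in step 6. The step needs 1,4- over 1,2-addition, which copper secures, and conjugate addition faster than removal of the acidic benzylic C7–H, which the low basicity of an α-silyl Grignard reagent, the low temperature and the slow addition of 6 to the preformed cuprate secure. The aldehyde is added in excess only after 6 is consumed, so that residual 8 is absorbed without starving the enolate and 9 does not add to unreacted butenolide, and the mixture is quenched cold so that the aldolate neither reverts nor attacks the Si–O-iPr group.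

Step 6
Reactants: 10 all-trans aldol lactone (both carbinol epimers)
Product: 12 (3E,4R,5R)-5-Ar-3-(Ar-methylidene)-4-{[dimethyl(propan-2-yloxy)silyl]methyl}dihydrofuran-2(3H)-one, via benzylic mesylate 11 (not isolated)
Conditions: MsCl (1.5 equiv), Et3N (3 equiv), CH2Cl2, 0 °C; then DBU (3 equiv), 0 °C to rt
Reagents that add atoms: none
Why: Aldol dehydration by mesylation and E1cB elimination through the lactone enolate; both carbinol epimers converge on the aryl-conjugated (E)-benzylidene lactone, C8' becomes trigonal, and C7 and C8 are untouched as long as exposure to DBU is kept short.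

Step 7
Reactants: 12 (E)-benzylidene lactone
Product: 13 (3S,4R,5R)-5-Ar-3-(Ar-methyl)-4-{[dimethyl(propan-2-yloxy)silyl]methyl}dihydrofuran-2(3H)-one (benzyl cis to the silylmethyl arm; ring A trans to it)
Conditions: H2 (3 atm), Rh/Al2O3 (5 wt %), EtOAc, rt
Reagents that add atoms: none
Why: Heterogeneous catalytic hydrogenation adds H2 syn from the less hindered face; in the (E)-benzylidene lactone, allylic 1,3-strain with the aryl group forces the C8 silylmethyl arm pseudo-axial, so hydrogen arrives opposite C9 and the benzyl group ends up cis to C9 (C8' set by C8). Rh/Al2O3 is used because Pd/C would hydrogenolyse the benzylic C7–O bond of the lactone.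

Step 8
Reactants: 13 cis-lactone
Product: 14 (3S,4R,5R)-5-Ar-3-(Ar-methyl)-4-{[dimethyl(propan-2-yloxy)silyl]methyl}tetrahydrofuran-2-ol (lactol; anomeric mixture)
Conditions: i-Bu2AlH (1.2 equiv), CH2Cl2, −78 °C; aq. potassium sodium tartrate
Reagents that add atoms: none
Why: Partial reduction of a γ-lactone with i-Bu2AlH at −78 °C stops at the stable tetrahedral aluminium hemiacetal; no base is present that could epimerise the contra-thermodynamic C8' centre.

Step 9
Reactants: 14 lactol
Product: 15 (2R,3R,4S)-2-Ar-4-(Ar-methyl)-3-{[dimethyl(propan-2-yloxy)silyl]methyl}tetrahydrofuran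
Conditions: Et3SiH (3 equiv), BF3·OEt2 (1.5 equiv), CH2Cl2, −78 °C; sat. aq. NaHCO3 at −78 °C
Reagents that add atoms: none
Why: Ionic hydrogenation of a lactol: BF3·OEt2 ionises the anomeric C–O bond to the cyclic oxocarbenium ion, which Et3SiH reduces at C9'; no stereocentre is formed, the acetal carbon ionises far faster than the C7 benzylic ether at −78 °C, and any exchange of Si–O-iPr for Si–F is harmless because both silanes undergo the next oxidation.

Step 10
Reactants: 15 bis-silyl ether silane
Product: 16 (−)-lariciresinol, [(2R,3S,4S)-2-(4-hydroxy-3-methoxyphenyl)-4-(4-hydroxy-3-methoxybenzyl)tetrahydrofuran-3-yl]methanol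
Conditions: KF (4 equiv), KHCO3 (2 equiv), 30% aq. H2O2, THF/MeOH (1:1), rt to 40 °C; aq. Na2S2O3
Reagents that add atoms: hydrogen peroxide, OO
Why: Tamao oxidation: fluoride and hydroperoxide form a pentacoordinate silicate and C9 migrates from silicon to oxygen with retention, C8 being untouched (its descriptor changes from R to S only because oxygen replaces silicon in the priority order); the same fluoride/bicarbonate/methanol medium cleaves both aryl silyl ethers, so the triol is obtained in one operation.

Step 11
Reactants: 16 (−)-lariciresinol; 17 4-hydroxybenzoic acid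
Product: 18 agastinol, [(2R,3S,4S)-2-(4-hydroxy-3-methoxyphenyl)-4-(4-hydroxy-3-methoxybenzyl)tetrahydrofuran-3-yl]methyl 4-hydroxybenzoate
Conditions: 17 (1.5 equiv), PPh3 (1.3 equiv), DIAD (1.3 equiv), THF, 0 °C to rt
Reagents that add atoms: none
Why: Mitsunobu esterification: the single aliphatic hydroxyl (C9, primary, no stereocentre) becomes the alkoxyphosphonium ion and is displaced by the carboxylate of 17; the carboxylic acid is far more acidic than any phenol present and is kept in excess over the betaine, so carboxylate and not phenoxide is the nucleophile, and no acylating agent that could esterify a phenol is involved.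

**Compound list**

1 | vanillin (4-hydroxy-3-methoxybenzaldehyde) | COc1cc(C=O)ccc1O | starting material
2 | 4-[(tert-butyldimethylsilyl)oxy]-3-methoxybenzaldehyde | COc1cc(C=O)ccc1O[Si](C)(C)C(C)(C)C | intermediate
3 | methyl propiolate | C#CC(=O)OC | starting material
4 | methyl (4S)-4-{4-[(tert-butyldimethylsilyl)oxy]-3-methoxyphenyl}-4-hydroxybut-2-ynoate | COC(=O)C#C[C@@H](O)c1ccc(O[Si](C)(C)C(C)(C)C)c(OC)c1 | intermediate
5 | methyl (2Z,4R)-4-{4-[(tert-butyldimethylsilyl)oxy]-3-methoxyphenyl}-4-hydroxybut-2-enoate (formed in situ) | COC(=O)/C=C\[C@@H](O)c1ccc(O[Si](C)(C)C(C)(C)C)c(OC)c1 | intermediate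
6 | (5R)-5-{4-[(tert-butyldimethylsilyl)oxy]-3-methoxyphenyl}furan-2(5H)-one | O=C1C=C[C@H](c2ccc(O[Si](C)(C)C(C)(C)C)c(OC)c2)O1 | intermediate
7 | (chloromethyl)(isopropoxy)dimethylsilane | CC(C)O[Si](C)(C)CCl | starting material
8 | {[dimethyl(propan-2-yloxy)silyl]methyl}magnesium chloride | CC(C)O[Si](C)(C)C[Mg]Cl | intermediate
9 | chloromagnesium enolate of (4R,5R)-5-Ar-4-{[dimethyl(propan-2-yloxy)silyl]methyl}dihydrofuran-2(3H)-one, aryl trans to the silylmethyl arm (formed in situ) | Cl[Mg]OC1=C[C@@H](C[Si](C)(C)OC(C)C)[C@H](c2ccc(O[Si](C)(C)C(C)(C)C)c(OC)c2)O1 | intermediate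
10 | (3S,4R,5R)-5-Ar-3-[hydroxy(Ar)methyl]-4-{[dimethyl(propan-2-yloxy)silyl]methyl}dihydrofuran-2(3H)-one, all-trans on the ring, mixture of carbinol epimers ((R)-carbinol drawn) | COc1cc([C@H](O)[C@H]2C(=O)O[C@@H](c3ccc(O[Si](C)(C)C(C)(C)C)c(OC)c3)[C@@H]2C[Si](C)(C)OC(C)C)ccc1O[Si](C)(C)C(C)(C)C | intermediate
11 | methanesulfonate of 10 at the carbinol oxygen (formed in situ; one epimer drawn) | COc1cc([C@H](OS(C)(=O)=O)[C@H]2C(=O)O[C@@H](c3ccc(O[Si](C)(C)C(C)(C)C)c(OC)c3)[C@@H]2C[Si](C)(C)OC(C)C)ccc1O[Si](C)(C)C(C)(C)C | intermediate
12 | (3E,4R,5R)-5-Ar-3-(Ar-methylidene)-4-{[dimethyl(propan-2-yloxy)silyl]methyl}dihydrofuran-2(3H)-one | COc1cc(/C=C2/C(=O)O[C@@H](c3ccc(O[Si](C)(C)C(C)(C)C)c(OC)c3)[C@@H]2C[Si](C)(C)OC(C)C)ccc1O[Si](C)(C)C(C)(C)C | intermediate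
13 | (3S,4R,5R)-5-Ar-3-(Ar-methyl)-4-{[dimethyl(propan-2-yloxy)silyl]methyl}dihydrofuran-2(3H)-one (3,4-cis, 4,5-trans) | COc1cc(C[C@@H]2C(=O)O[C@@H](c3ccc(O[Si](C)(C)C(C)(C)C)c(OC)c3)[C@@H]2C[Si](C)(C)OC(C)C)ccc1O[Si](C)(C)C(C)(C)C | intermediate
14 | (3S,4R,5R)-5-Ar-3-(Ar-methyl)-4-{[dimethyl(propan-2-yloxy)silyl]methyl}tetrahydrofuran-2-ol (anomeric mixture) | COc1cc(C[C@@H]2C(O)O[C@@H](c3ccc(O[Si](C)(C)C(C)(C)C)c(OC)c3)[C@@H]2C[Si](C)(C)OC(C)C)ccc1O[Si](C)(C)C(C)(C)C | intermediate
15 | (2R,3R,4S)-2-Ar-4-(Ar-methyl)-3-{[dimethyl(propan-2-yloxy)silyl]methyl}tetrahydrofuran | COc1cc(C[C@@H]2CO[C@@H](c3ccc(O[Si](C)(C)C(C)(C)C)c(OC)c3)[C@@H]2C[Si](C)(C)OC(C)C)ccc1O[Si](C)(C)C(C)(C)C | intermediate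
16 | (−)-lariciresinol, [(2R,3S,4S)-2-(4-hydroxy-3-methoxyphenyl)-4-(4-hydroxy-3-methoxybenzyl)tetrahydrofuran-3-yl]methanol | COc1cc(C[C@@H]2CO[C@@H](c3ccc(O)c(OC)c3)[C@@H]2CO)ccc1O | intermediate
17 | 4-hydroxybenzoic acid | O=C(O)c1ccc(O)cc1 | starting material
18 | agastinol, [(2R,3S,4S)-2-(4-hydroxy-3-methoxyphenyl)-4-(4-hydroxy-3-methoxybenzyl)tetrahydrofuran-3-yl]methyl 4-hydroxybenzoate | COc1cc(C[C@@H]2CO[C@@H](c3ccc(O)c(OC)c3)[C@@H]2COC(=O)c2ccc(O)cc2)ccc1O | target

**Step count and risks**

Total: 11 steps. Longest linear sequence: 10 steps (steps 1–3 and 5–11, from vanillin); step 4 is a one-step branch.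

Step 5 (key step). The most likely failure is loss of material or of enantiomeric purity by deprotonation of the benzylic C7–H of 6 before the cuprate has added. The second is incomplete or reversible aldol capture, with enolate 9 adding to unreacted 6 instead of to the electron-rich aldehyde. Fallback, from 6 (with 8) back to 10: the two events are separated. The conjugate addition is run alone under the same CuI catalysis and quenched cold by protonation, giving the saturated trans-lactone (4R,5R)-5-Ar-4-{[dimethyl(propan-2-yloxy)silyl]methyl}dihydrofuran-2(3H)-one F1. After isolation, F1 is deprotonated with LiN(SiMe3)2 in THF at −78 °C to its lithium enolate F2, which is treated with aldehyde 2 to give 10. The aldol then starts from a fully converted, purified lactone and a more reactive lithium enolate, and the same two bonds are formed.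

Step 7. The most likely failure is poor facial selectivity: ring A on C7 sits on the face from which hydrogen must arrive and may offset the shielding by the C8 arm. Migration of the double bond into the ring on the catalyst is a second risk. Fallback, from 12 back to 13: the hydrogenation is run to completion regardless of the ratio. The C8' epimer, the all-trans lactone (3R,4R,5R)-5-Ar-3-(Ar-methyl)-4-{[dimethyl(propan-2-yloxy)silyl]methyl}dihydrofuran-2(3H)-one F3, alone or mixed with 13, is converted with KN(SiMe3)2 in THF at −78 °C into the potassium enolate F4. F4 is protonated at −78 °C with 2,6-di-tert-butyl-4-methylphenol. A proton donor attacks only C8' and is steered by the adjacent C8 substituent, so kinetic protonation anti to the silylmethyl arm should give the cis-lactone 13.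

Step 9. The most likely failure is ionisation of the C7 benzylic ether by BF3·OEt2 alongside the intended ionisation at C9', leading to epimerisation at C7 or Friedel–Crafts closure by ring B. Fallback, from 14 back to 15, by a neutral radical route: lactol 14 is converted with PhSSPh and n-Bu3P in THF at rt into the S-phenyl monothioacetal, (3S,4R,5R)-5-Ar-3-(Ar-methyl)-4-{[dimethyl(propan-2-yloxy)silyl]methyl}-2-(phenylsulfanyl)tetrahydrofuran F5. The C–S bond of F5 is reduced with Ph3SnH and AIBN in toluene at 110 °C to give 15. No cation is formed at any carbon.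

Step 11. The most likely failure is competing O-alkylation by a phenoxide. The paraben-type phenol of 17 and of product 18 is the most acidic phenol present and could give aryl ethers or oligomers once the carboxylic acid is depleted. Fallback, from 16 back to 18: the Mitsunobu reaction is run with commercial 4-acetoxybenzoic acid, which removes that phenol, giving agastinol 4-O-acetate F6. The aryl acetate of F6 is then cleaved with NH4OAc in aqueous MeOH at rt, conditions that leave the alkyl benzoate intact, to give 18.

**Further compounds**

F1 | step 5 | (4R,5R)-5-{4-[(tert-butyldimethylsilyl)oxy]-3-methoxyphenyl}-4-{[dimethyl(propan-2-yloxy)silyl]methyl}dihydrofuran-2(3H)-one | O=C1C[C@@H](C[Si](C)(C)OC(C)C)[C@H](c2ccc(O[Si](C)(C)C(C)(C)C)c(OC)c2)O1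
F2 | step 5 | lithium enolate of F1 | [Li]OC1=C[C@@H](C[Si](C)(C)OC(C)C)[C@H](c2ccc(O[Si](C)(C)C(C)(C)C)c(OC)c2)O1
F3 | step 7 | (3R,4R,5R)-5-Ar-3-(Ar-methyl)-4-{[dimethyl(propan-2-yloxy)silyl]methyl}dihydrofuran-2(3H)-one (all-trans C8' epimer of 13) | COc1cc(C[C@H]2C(=O)O[C@@H](c3ccc(O[Si](C)(C)C(C)(C)C)c(OC)c3)[C@@H]2C[Si](C)(C)OC(C)C)ccc1O[Si](C)(C)C(C)(C)C
F4 | step 7 | potassium enolate of F3 and 13 | COc1cc(CC2=C(O[K])O[C@@H](c3ccc(O[Si](C)(C)C(C)(C)C)c(OC)c3)[C@@H]2C[Si](C)(C)OC(C)C)ccc1O[Si](C)(C)C(C)(C)C
F5 | step 9 | (3S,4R,5R)-5-Ar-3-(Ar-methyl)-4-{[dimethyl(propan-2-yloxy)silyl]methyl}-2-(phenylsulfanyl)tetrahydrofuran (anomeric mixture) | COc1cc(C[C@@H]2C(Sc3ccccc3)O[C@@H](c3ccc(O[Si](C)(C)C(C)(C)C)c(OC)c3)[C@@H]2C[Si](C)(C)OC(C)C)ccc1O[Si](C)(C)C(C)(C)C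
F6 | step 11 | agastinol 4-O-acetate, [(2R,3S,4S)-2-(4-hydroxy-3-methoxyphenyl)-4-(4-hydroxy-3-methoxybenzyl)tetrahydrofuran-3-yl]methyl 4-acetoxybenzoate | COc1cc(C[C@@H]2CO[C@@H](c3ccc(O)c(OC)c3)[C@@H]2COC(=O)c2ccc(OC(C)=O)cc2)ccc1O
A1 | alternative 1 | propargyl alcohol | C#CCO
A2 | alternative 1 | dimethyl 2-[4-(benzyloxy)-3-methoxybenzylidene]malonate | COC(=O)C(=Cc1ccc(OCc2ccccc2)c(OC)c1)C(=O)OC
A3 | alternative 1 | 1-(benzyloxy)-4-iodo-2-methoxybenzene | COc1cc(I)ccc1OCc1ccccc1
A4 | alternative 1 | dimethyl (2S,4Z)-2-[4-(benzyloxy)-3-methoxyphenyl]-4-[4-(benzyloxy)-3-methoxybenzylidene]tetrahydrofuran-3,3-dicarboxylate (C7 in the spatial sense of 18) | COc1cc(/C=C2\CO[C@@H](c3ccc(OCc4ccccc4)c(OC)c3)C2(C(=O)OC)C(=O)OC)ccc1OCc1ccccc1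
A5 | alternative 2 | (1R,2S)-1-[4-(benzyloxy)-3-methoxyphenyl]-2-{[(tert-butyldimethylsilyl)oxy]methyl}but-3-yn-1-ol | C#C[C@@H](CO[Si](C)(C)C(C)(C)C)[C@@H](O)c1ccc(OCc2ccccc2)c(OC)c1
A6 | alternative 2 | (4S,5R)-5-[4-(benzyloxy)-3-methoxyphenyl]-4-{[(tert-butyldimethylsilyl)oxy]methyl}dihydrofuran-3(2H)-one | O=C1CO[C@@H](c2ccc(OCc3ccccc3)c(OC)c2)[C@@H]1CO[Si](C)(C)C(C)(C)C
A7 | alternative 3 | (2S,3S)-2,3-bis[4-(benzyloxy)-3-methoxybenzyl]-4-hydroxybutyl 4-(benzyloxy)benzoate | COc1cc(C[C@H](CO)[C@H](Cc2ccc(OCc3ccccc3)c(OC)c2)COC(=O)c2ccc(OCc3ccccc3)cc2)ccc1OCc1ccccc1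
A8 | alternative 3 | tri-O-benzyl agastinol, [(2R,3S,4S)-2-[4-(benzyloxy)-3-methoxyphenyl]-4-[4-(benzyloxy)-3-methoxybenzyl]tetrahydrofuran-3-yl]methyl 4-(benzyloxy)benzoate | COc1cc(C[C@@H]2CO[C@@H](c3ccc(OCc4ccccc4)c(OC)c3)[C@@H]2COC(=O)c2ccc(OCc3ccccc3)cc2)ccc1OCc1ccccc1
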